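## Structural features

The target 22 is an acyclic diarylheptanoid. Its seven-carbon chain (C1–C7) is bonded at C1 to a 4-hydroxy-3-methoxyphenyl (guaiacyl) ring and at C7 to a 4-hydroxy-3,5-dimethoxyphenyl (syringyl) ring, and these two arenes are the only rings. Secondary hydroxyl groups sit at C3 and C5, both (S), which makes an anti-1,3-diol. The two stereocentres are not adjacent but are separated by the C4 methylene, so neither can be set by vicinal induction from the other. Without the extra methoxy group the molecule would be C2-symmetric, so any two-directional tactic has to differentiate the chain ends. The fragile elements are the two electron-rich free phenols (air oxidation under base, especially the syringyl unit) and, in unsaturated precursors, benzylic or allylic C–O bonds that ionise easily next to such rings. The real difficulty is absolute and relative control of a remote anti-1,3-diol flanked by two CH2CH2Ar arms that offer no handle. The feature exploited is that C3 lies two carbons from the guaiacyl ring (via C2 and C1) and C5 two carbons from the syringyl ring (via C6 and C7). Oxygen can therefore be installed under reagent control at benzylic C1 and C7 and then moved across C2=C3 and C5=C6 to C3 and C5, leaving aryl-conjugated C1=C2 and C6=C7 alkenes that are simply saturated.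

## Logic of the disconnections

22 ⇒ 21. Four acyl C–O bonds are cut (two acetates on O3 and O5, two pivalates on the phenolic oxygens). The phenols stay masked as electron-withdrawing esters until the end, so that every earlier intermediate is non-acidic, not oxidisable and a poor benzylic cation stabiliser. Nothing is gained in skeleton; the demand is one mild solvolysis that also removes the hindered syringyl pivalate without exposing phenolates to air.

21 ⇒ 20. Unsaturation is reintroduced at C1=C2 and C6=C7. These styrenes are the thermodynamic sink of the key step, so they are the natural retron. The forward step must saturate two conjugated trans-disubstituted alkenes without hydrogenolysis of the allylic C3–O and C5–O bonds.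

20 ⇒ 17. The C3–O and C5–O bonds are cut and the acetates reattached at C1 and C7, with the alkenes moving to C2=C3 and C5=C6. This turns the remote anti-1,3-diol into two independent benzylic allylic esters, each reachable by enantioselective addition to an aryl aldehyde. The forward step must deliver two suprafacial 1,3-shifts with complete chirality transfer, no benzylic ionisation and no interference from the skipped diene.

17 ⇒ 13 + 4. The C6–C7 bond (and the O-acetyl bond at C7) is cut between an aryl aldehyde and an (E)-alkenyl nucleophile derived from a terminal alkyne. This is convergent and brings in the syringyl ring together with the C7 stereocentre. It demands hydrometalation of the terminal alkyne only, and catalyst-controlled Re-face addition that ignores the remote C1 centre. The C1 carbinol is already an acetate at this stage, so no free hydroxyl consumes borane or competes as a ligand for zinc.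

13 ⇒ 12. The C(sp)–Si bond is cut. The silyl cap is what differentiates the two termini of the five-carbon linchpin so that two different aldehydes can be attached in sequence. Its removal must be close to neutral, to spare the acetate, the aryl pivalate and the base-sensitive skipped enyne.

12 ⇒ 8 + 2. The C1–C2 bond (and the O-acetyl bond at C1) is cut by the same aldehyde alkenylation logic. The forward step must hydroborate the free alkyne in the presence of the silyl-capped one and acetylate the zinc alkoxide in the same flask.

8 ⇒ 5 + 6. The propargylic C4–C5 bond is cut, giving two commodity pieces and the whole C2–C6 unit in one step. The coupling must be SN2 and not SN2', and must not isomerise the 1,4-diyne.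

2 ⇒ 1 and 4 ⇒ 3. The phenolic O-acyl bonds are cut. Pivalate is chosen because it is a poor acyl donor towards zinc alkoxides and a weak para donor.

## Other disconnections considered

Alternative 1: The cut is at C1–C2 and C3–O, with O5 tied temporarily to C1, so the chain is folded into the tetrahydropyran A1. A1 would come from the (S)-homoallylic alcohol A2 (C3–C7 with the syringyl ring, phenol as benzyl ether) and the aryl aldehyde A3 (C1 with the guaiacyl ring, phenol as acetate). The forward key step is an acid-promoted Prins cyclisation: condensation to an oxocarbenium ion, attack of the alkene through a chair with all three substituents equatorial, and capture of the C3 cation by trifluoroacetate. It makes O–C1, C1–C2 and C3–O at once. The 4,6-cis relationship in the ring corresponds to the anti (3S,5S) diol once the benzylic C1–O bond is hydrogenolysed (H2, Pd/C).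
- In its favour: a single stereocentre (C5 of A2) is relayed to C3 by the strong bias of a chair, three bonds form in one operation, and the two arenes enter in separate fragments.
- Against it here: the aryl aldehyde is electron-rich, so the benzylic oxocarbenium ion is prone to 2-oxonia-Cope exchange, which would erode enantiomeric purity and scramble side chains (hence the acetate on the phenol). The same acetate makes the later reductive opening of the O–C1 bond harder. A2 needs its own enantioselective allylation after a three-carbon homologation of the syringyl aldehyde.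
- Comparison: on stereochemical economy this alternative is the better plan (one reagent-controlled centre instead of two, relative configuration fixed by a ring). On differentiating the chain ends the two plans are equal. Mechanistically both hinge on the electronics of a benzylic position, in opposite senses: the Prins route needs a benzylic cation stable enough to form but not so stable that it equilibrates, whereas the chosen plan only has to avoid that cation. In step count the alternative is estimated at ten to eleven steps against nine.

Alternative 2: The cut is at C2–C3 and C5–C6, leaving C3–C4–C5 as propane-1,3-diol A4 and the flanks as allyl acetate A5. The forward key step is an iridium-catalysed transfer-hydrogenative double allylation. A chiral cyclometallated iridium complex (from [Ir(cod)Cl]2, a biaryl bisphosphine and a nitrobenzoic acid) dehydrogenates each carbinol end in turn and allylates the aldehyde so formed, giving the C2-symmetric diol A6.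
- In its favour: both stereocentres are created at their final positions in one catalytic step from achiral feedstock. Because two enantioselective events are coupled, the minor enantiomer is diverted largely into a separable meso-type diastereomer. On enantiopurity, and on needing no later oxygen migration, it is the better plan.
- Against it here: A6 is C2-symmetric while the target is not, so the ends must be told apart statistically. Each allyl group also delivers one carbon too many (only its CH2 and CH carbons map onto C2/C1 and C6/C7). After diol protection the terminal carbons must be cut off oxidatively to a bis(β-alkoxy aldehyde) prone to elimination, the arenes added as organometallics, and the resulting benzylic carbinols removed again.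
- Comparison: structurally the alternative builds the diol core more directly but discards two carbons and creates and destroys two further oxygenated centres. Mechanistically both plans rest on catalyst-controlled carbonyl addition, the alternative needing no chirality transfer. In step economy it is clearly behind (about ten to twelve steps plus a statistical desymmetrisation).

Alternative 3: The cut is at C1–C2 and C6–C7. C2–C6 with both oxygens becomes the C2-symmetric bis-epoxide A7, (2R,4R)-1,2:4,5-diepoxypentane. Each arene arrives with its benzylic carbon as an acyl-anion equivalent: the benzyl-protected 2-aryl-1,3-dithianes A8 (guaiacyl) and A9 (syringyl). In the forward key step lithiated A8 opens one terminal epoxide carbon and lithiated A9 the other, giving the bis-dithiane diol A10. The stereocentres are not touched, so A10 has exactly the spatial arrangement of the target. By the CIP rules, however, A10 must be called (3R,5R) and not (3S,5S), because the sulfur-bearing C1 and C7 outrank C4; the descriptors revert to (S,S) once the dithianes are reduced away.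
- In its favour: the stereocentres come from a building block of fixed configuration and cannot be eroded in the coupling, so on stereochemical certainty it is the better plan. The ends are differentiated simply by adding the two nucleophiles in sequence, on which it is the equal of the chosen plan.
- Against it here: A7 is not a commodity and needs its own enantioselective preparation of three to four steps. The first opening has to stop at the mono-adduct. Stabilised aryl dithiane anions are sluggish towards epoxides and usually need polar additives. Two dithianes must then be reduced to CH2 with a large excess of Ni (Raney type), which produces much sulfur and metal waste, although it could remove the benzyl ethers in the same operation.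
- Comparison: structurally it is the most modular of the plans. Mechanistically it uses only polar, uncatalysed bond formation where the chosen plan relies on two catalytic asymmetric additions and a catalytic rearrangement. In step economy it is estimated at ten to twelve steps against nine.

Key step: step 7

Remark: chain atoms are numbered as in the target (C1 on the guaiacyl ring, C7 on the syringyl ring); (+)-MIB, the (2R) enantiomer of 3-exo-morpholinoisoborneol, is assumed to direct alkenyl transfer to the Re face of aryl aldehydes, mirroring the Si-face delivery by the (2S)-(−) ligand.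

## Route

Step 1
Reactants: 1 vanillin
Product: 2 4-formyl-2-methoxyphenyl pivalate
Conditions: PivCl (1.2 equiv), Et3N (1.5 equiv), DMAP (5 mol%), CH2Cl2, 0 °C → rt
Reagents that add atoms: pivaloyl chloride, CC(C)(C)C(=O)Cl
Why: DMAP-catalysed O-acylation of the phenol (nucleophilic acyl substitution); the aldehyde is untouched and no stereocentre is involved. The pivalate is chosen because it resists acyl transfer to zinc alkoxides in steps 4 and 6 and weakens the para oxygen as a donor for step 7.

Step 2
Reactants: 3 syringaldehyde
Product: 4 4-formyl-2,6-dimethoxyphenyl pivalate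
Conditions: PivCl (1.5 equiv), Et3N (2 equiv), DMAP (10 mol%), CH2Cl2, 0 °C → rt
Reagents that add atoms: pivaloyl chloride, CC(C)(C)C(=O)Cl
Why: The same DMAP-catalysed esterification; the two flanking methoxy groups slow acylation of this phenol, which the higher catalyst loading and a longer reaction time should compensate.

Step 3
Reactants: 5 ethynyltrimethylsilane; 6 propargyl bromide
Product: 8 trimethyl(penta-1,4-diyn-1-yl)silane, via alkynylmagnesium bromide 7 (not isolated)
Conditions: EtMgBr (1.0 equiv), THF, 0 °C → rt; CuCl (5 mol%); 6 (1.1 equiv, 80 wt% in toluene, slow addition), 0 → 45 °C; aq. NH4Cl; distillation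
Reagents that add atoms: none
Why: EtMgBr deprotonates 5 to the alkynyl Grignard 7, which displaces bromide from the propargylic carbon of 6 under CuCl catalysis (copper-catalysed alkynyl–propargyl SN2 coupling) to give the skipped diyne. Slow addition of the electrophile and no excess of Grignard limit SN2' allene formation and proton exchange, and the product is distilled without contact with base.

Step 4
Reactants: 8 trimethyl(penta-1,4-diyn-1-yl)silane; 2 4-formyl-2-methoxyphenyl pivalate
Product: 12 (1R,2E)-1-[3-methoxy-4-(pivaloyloxy)phenyl]-6-(trimethylsilyl)hex-2-en-5-yn-1-yl acetate, via alkenylborane 9 (not isolated), via alkenyl(methyl)zinc 10 (not isolated), via methylzinc alkoxide 11 (not isolated)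
Conditions: Cy2BH (1.05 equiv, from BH3·SMe2 and cyclohexene), toluene, 0 °C → rt; Me2Zn (1.3 equiv), −78 °C; (+)-MIB (5 mol%), 2 (0.9 equiv), −20 → 0 °C; Ac2O (3 equiv), 0 °C → rt; aq. NH4Cl
Reagents that add atoms: acetic anhydride, CC(=O)OC(C)=O
Why: Cy2BH adds syn and anti-Markovnikov to the unhindered terminal alkyne (the silyl-capped alkyne is much slower) to give (E)-alkenylborane 9, and boron-to-zinc exchange with Me2Zn gives 10 with retention of alkene geometry. The zinc amino-alkoxide formed from (+)-MIB directs alkenyl transfer to the Re face of 2 (ligand-controlled catalytic asymmetric alkenylzinc addition), which sets C1 as (R). The zinc alkoxide 11 is acetylated in the same flask, and the aryl pivalate is inert to the borane and the organozinc at these temperatures.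

Step 5
Reactants: 12 (1R,2E)-1-[3-methoxy-4-(pivaloyloxy)phenyl]-6-(trimethylsilyl)hex-2-en-5-yn-1-yl acetate
Product: 13 (1R,2E)-1-[3-methoxy-4-(pivaloyloxy)phenyl]hex-2-en-5-yn-1-yl acetate
Conditions: AgNO3 (10 mol%), acetone/H2O/CH2Cl2, rt, dark
Reagents that add atoms: none
Why: Silver-catalysed protodesilylation of an alkynylsilane: silver ion activates the alkyne towards attack of water at silicon and the silver acetylide is protonated by the medium, so the reaction runs near neutral pH. The acetate, the pivalate and the skipped enyne (no prototropic shift to an allene or conjugated enyne) should survive, and C1 is not touched.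

Step 6
Reactants: 13 (1R,2E)-1-[3-methoxy-4-(pivaloyloxy)phenyl]hex-2-en-5-yn-1-yl acetate; 4 4-formyl-2,6-dimethoxyphenyl pivalate
Product: 17 (1R,2E,5E,7R)-7-[3,5-dimethoxy-4-(pivaloyloxy)phenyl]-1-[3-methoxy-4-(pivaloyloxy)phenyl]hepta-2,5-diene-1,7-diyl diacetate, via alkenylborane 14 (not isolated), via alkenyl(methyl)zinc 15 (not isolated), via methylzinc alkoxide 16 (not isolated)
Conditions: Cy2BH (1.05 equiv, from BH3·SMe2 and cyclohexene), toluene, 0 °C → rt; Me2Zn (1.3 equiv), −78 °C; (+)-MIB (10 mol%), 4 (1.0 equiv), −20 → 0 °C; Ac2O (3 equiv), 0 °C → rt; aq. NH4Cl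
Reagents that add atoms: acetic anhydride, CC(=O)OC(C)=O
Why: The same hydroboration, boron-to-zinc exchange and ligand-controlled alkenylzinc addition as in step 4; Cy2BH selects the terminal alkyne over the internal 1,2-disubstituted alkene and does not reduce the esters. (+)-MIB again directs Re-face attack on 4, so C7 is set as (R) by the catalyst independently of the remote C1 centre. Material of the wrong configuration at either centre ends up mainly as the separable (1R*,7S*) diastereomer, so the enantiomeric purity of 17 should exceed that of either single addition.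

Step 7
Reactants: 17 (1R,2E,5E,7R)-7-[3,5-dimethoxy-4-(pivaloyloxy)phenyl]-1-[3-methoxy-4-(pivaloyloxy)phenyl]hepta-2,5-diene-1,7-diyl diacetate
Product: 20 (1E,3R,5R,6E)-7-[3,5-dimethoxy-4-(pivaloyloxy)phenyl]-1-[3-methoxy-4-(pivaloyloxy)phenyl]hepta-1,6-diene-3,5-diyl diacetate, via guaiacyl-side transposed diacetate 18 (not isolated), via syringyl-side transposed diacetate 19 (not isolated)
Conditions: PdCl2(MeCN)2 (10 mol%), THF, 0 °C → rt, Ar
Reagents that add atoms: none
Why: Phosphine-free divalent palladium binds each alkene on the face opposite its acetate, and the acetate carbonyl oxygen adds to C3 (or C5) in an anti-oxypalladation that gives a 2-methyl-1,3-dioxan-2-ylium ring with a C–Pd σ-bond at C2 (or C6). Anti-elimination of palladium together with the C1–O (or C7–O) bond opens this ring again and releases the 1,3-transposed acetate, so no ring persists in the product; the transient ring forms in a 6-endo-trig mode. The closest known reaction type is the divalent-palladium-catalysed formal [3,3]-sigmatropic (cyclisation-induced) rearrangement of allylic acetates with 1,3-chirality transfer, here run at two independent sites of one molecule through the mono-transposed compounds 18 and 19. In the chair-like dioxanylium intermediate the aryl group on C1 (C7) and the chain on C3 (C5) are both equatorial, which fixes the (E) geometry of the new C1=C2 and C6=C7 alkenes and makes oxygen arrive at C3 (C5) on the same face of the allyl unit from which it leaves C1 (C7). The new stereocentres C3 and C5 are therefore controlled only by the C1 and C7 centres of 17: (1R,2E) gives (1E,3R) and (5E,7R) gives (5R,6E). The step needs suprafacial transfer and not ionisation; this is secured by the pivaloyloxy groups, which make both arenes poor cation stabilisers, by the absence of phosphines and of zerovalent palladium (no π-allyl pathway), and by a non-ionising solvent at room temperature. Each shift is an equilibrium drawn to the product side by conjugation of the new alkene with its arene, and after the first shift the substrate no longer contains the chelating, isomerisation-prone skipped diene.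

Step 8
Reactants: 20 (1E,3R,5R,6E)-7-[3,5-dimethoxy-4-(pivaloyloxy)phenyl]-1-[3-methoxy-4-(pivaloyloxy)phenyl]hepta-1,6-diene-3,5-diyl diacetate
Product: 21 (3S,5S)-7-[3,5-dimethoxy-4-(pivaloyloxy)phenyl]-1-[3-methoxy-4-(pivaloyloxy)phenyl]heptane-3,5-diyl diacetate
Conditions: H2 (4 bar), RhCl(PPh3)3 (10 mol%), toluene/EtOH 1:1, rt
Reagents that add atoms: none
Why: Homogeneous hydrogenation with RhCl(PPh3)3 reduces the two 1,2-disubstituted styrenyl alkenes without passing through π-allyl species, so the allylic C3–O and C5–O acetates should not be hydrogenolysed, and the esters and arenes are inert. C3 and C5 are untouched; their descriptors change from (R,R) to (S,S) only because C2 and C6 lose CIP priority on saturation.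

Step 9
Reactants: 21 (3S,5S)-7-[3,5-dimethoxy-4-(pivaloyloxy)phenyl]-1-[3-methoxy-4-(pivaloyloxy)phenyl]heptane-3,5-diyl diacetate
Product: 22 (3S,5S)-1-(4-hydroxy-3-methoxyphenyl)-7-(4-hydroxy-3,5-dimethoxyphenyl)heptane-3,5-diol
Conditions: K2CO3 (6 equiv), MeOH (degassed), Ar, rt → 45 °C; AcOH to pH 6
Reagents that add atoms: none
Why: Base-mediated transesterification with methanol (Zemplén-type methanolysis) cleaves the two secondary acetates and the two aryl pivalates, which are activated phenol esters; the hindered syringyl pivalate is the slowest, hence the gentle warming. C3 and C5 carry no acidic hydrogen and there is no carbonyl for retro-aldol cleavage, so the stereocentres are not at risk; air is excluded and the mixture neutralised before work-up to protect the phenolates.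

## Compound list

1 | vanillin (4-hydroxy-3-methoxybenzaldehyde) | COc1cc(C=O)ccc1O | starting material
2 | 4-formyl-2-methoxyphenyl pivalate | COc1cc(C=O)ccc1OC(=O)C(C)(C)C | intermediate
3 | syringaldehyde (4-hydroxy-3,5-dimethoxybenzaldehyde) | COc1cc(C=O)cc(OC)c1O | starting material
4 | 4-formyl-2,6-dimethoxyphenyl pivalate | COc1cc(C=O)cc(OC)c1OC(=O)C(C)(C)C | intermediate
5 | ethynyltrimethylsilane | C#C[Si](C)(C)C | starting material
6 | propargyl bromide (3-bromoprop-1-yne) | C#CCBr | starting material
7 | [(trimethylsilyl)ethynyl]magnesium bromide | C[Si](C)(C)C#C[Mg]Br | intermediate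
8 | trimethyl(penta-1,4-diyn-1-yl)silane | C#CCC#C[Si](C)(C)C | intermediate
9 | dicyclohexyl[(1E)-5-(trimethylsilyl)pent-1-en-4-yn-1-yl]borane | C[Si](C)(C)C#CC/C=C/B(C1CCCCC1)C1CCCCC1 | intermediate
10 | methyl[(1E)-5-(trimethylsilyl)pent-1-en-4-yn-1-yl]zinc | C[Zn]/C=C/CC#C[Si](C)(C)C | intermediate
11 | methylzinc (1R,2E)-1-[3-methoxy-4-(pivaloyloxy)phenyl]-6-(trimethylsilyl)hex-2-en-5-yn-1-olate | COc1cc([C@H](O[Zn]C)/C=C/CC#C[Si](C)(C)C)ccc1OC(=O)C(C)(C)C | intermediate
12 | (1R,2E)-1-[3-methoxy-4-(pivaloyloxy)phenyl]-6-(trimethylsilyl)hex-2-en-5-yn-1-yl acetate | COc1cc([C@H](OC(C)=O)/C=C/CC#C[Si](C)(C)C)ccc1OC(=O)C(C)(C)C | intermediate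
13 | (1R,2E)-1-[3-methoxy-4-(pivaloyloxy)phenyl]hex-2-en-5-yn-1-yl acetate | COc1cc([C@H](OC(C)=O)/C=C/CC#C)ccc1OC(=O)C(C)(C)C | intermediate
14 | (1R,2E,5E)-6-(dicyclohexylboranyl)-1-[3-methoxy-4-(pivaloyloxy)phenyl]hexa-2,5-dien-1-yl acetate | COc1cc([C@H](OC(C)=O)/C=C/C/C=C/B(C2CCCCC2)C2CCCCC2)ccc1OC(=O)C(C)(C)C | intermediate
15 | (1R,2E,5E)-1-[3-methoxy-4-(pivaloyloxy)phenyl]-6-(methylzincio)hexa-2,5-dien-1-yl acetate | COc1cc([C@H](OC(C)=O)/C=C/C/C=C/[Zn]C)ccc1OC(=O)C(C)(C)C | intermediate
16 | methylzinc alkoxide of the (1R,2E,5E,7R)-1-acetoxy-hepta-2,5-dien-7-ol (C7–O–ZnCH3; arenes as in 17) | COc1cc([C@H](OC(C)=O)/C=C/C/C=C/[C@@H](O[Zn]C)c2cc(OC)c(OC(=O)C(C)(C)C)c(OC)c2)ccc1OC(=O)C(C)(C)C | intermediate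
17 | (1R,2E,5E,7R)-7-[3,5-dimethoxy-4-(pivaloyloxy)phenyl]-1-[3-methoxy-4-(pivaloyloxy)phenyl]hepta-2,5-diene-1,7-diyl diacetate | COc1cc([C@H](OC(C)=O)/C=C/C/C=C/[C@@H](OC(C)=O)c2cc(OC)c(OC(=O)C(C)(C)C)c(OC)c2)ccc1OC(=O)C(C)(C)C | intermediate
18 | (1E,3R,5E,7R)-7-[3,5-dimethoxy-4-(pivaloyloxy)phenyl]-1-[3-methoxy-4-(pivaloyloxy)phenyl]hepta-1,5-diene-3,7-diyl diacetate | COc1cc(/C=C/[C@H](OC(C)=O)C/C=C/[C@@H](OC(C)=O)c2cc(OC)c(OC(=O)C(C)(C)C)c(OC)c2)ccc1OC(=O)C(C)(C)C | intermediate
19 | (1R,2E,5R,6E)-7-[3,5-dimethoxy-4-(pivaloyloxy)phenyl]-1-[3-methoxy-4-(pivaloyloxy)phenyl]hepta-2,6-diene-1,5-diyl diacetate | COc1cc([C@H](OC(C)=O)/C=C/C[C@@H](OC(C)=O)/C=C/c2cc(OC)c(OC(=O)C(C)(C)C)c(OC)c2)ccc1OC(=O)C(C)(C)C | intermediate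
20 | (1E,3R,5R,6E)-7-[3,5-dimethoxy-4-(pivaloyloxy)phenyl]-1-[3-methoxy-4-(pivaloyloxy)phenyl]hepta-1,6-diene-3,5-diyl diacetate | COc1cc(/C=C/[C@H](OC(C)=O)C[C@@H](OC(C)=O)/C=C/c2cc(OC)c(OC(=O)C(C)(C)C)c(OC)c2)ccc1OC(=O)C(C)(C)C | intermediate
21 | (3S,5S)-7-[3,5-dimethoxy-4-(pivaloyloxy)phenyl]-1-[3-methoxy-4-(pivaloyloxy)phenyl]heptane-3,5-diyl diacetate | COc1cc(CC[C@H](OC(C)=O)C[C@@H](OC(C)=O)CCc2cc(OC)c(OC(=O)C(C)(C)C)c(OC)c2)ccc1OC(=O)C(C)(C)C | intermediate
22 | (3S,5S)-1-(4-hydroxy-3-methoxyphenyl)-7-(4-hydroxy-3,5-dimethoxyphenyl)heptane-3,5-diol | COc1cc(CC[C@H](O)C[C@@H](O)CCc2cc(OC)c(O)c(OC)c2)ccc1O | target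

## Step count and least certain steps

Total step count: 9. Longest linear sequence: 7 steps (steps 3 to 9, from 5 and 6); steps 1 and 2 are single-step side branches that feed 2 into step 4 and 4 into step 6.

Step 7 (key step). The most likely failure is loss of stereochemical fidelity through ionisation of a benzylic acetate, with palladium acting as a Lewis acid and returning racemised or regio-scrambled acetate. The second is stalling or alkene migration because the skipped 1,4-diene chelates the metal or is drawn into conjugation by adventitious palladium hydride. Incomplete second transposition is a lesser concern, since each equilibrium favours the styrene. The fallback sets out from 12 and returns to the route at 18, which needs only one transposition to reach 20: the two shifts are run one at a time, so that the catalyst never meets the skipped diene.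
- 12 is rearranged with PdCl2(MeCN)2 in THF to (1E,3R)-1-[3-methoxy-4-(pivaloyloxy)phenyl]-6-(trimethylsilyl)hex-1-en-5-yn-3-yl acetate F1.
- Silver-catalysed desilylation as in step 5 gives the terminal alkyne (1E,3R)-1-[3-methoxy-4-(pivaloyloxy)phenyl]hex-1-en-5-yn-3-yl acetate F2.
- Hydroboration with Cy2BH gives the alkenylborane F3, exchange with Me2Zn gives the alkenyl(methyl)zinc F4, and (+)-MIB-controlled addition to 4 gives the methylzinc alkoxide F5.
- F5 is acetylated in the flask to 18, and a single palladium-catalysed shift of the remaining benzylic acetate then gives 20.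

This costs one step, but each palladium step has a single reactive site and can be run colder and shorter.

Step 6. The most likely failure is insufficient catalyst control at C7: the substrate's own acetate and the accumulating zinc alkoxide can compete with the amino alcohol for zinc and open a ligand-free, unselective addition channel. Incomplete acetylation in the flask is the second risk. The fallback sets out from 13 and 4 and returns at 17, and replaces asymmetric induction by resolution.
- The addition is quenched with aq. NH4Cl in place of Ac2O, giving the (1R,2E,5E,7R)-7-hydroxy-hepta-2,5-dien-1-yl acetate F6 together with its (7S)-epimer F7.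
- Sharpless kinetic resolution (Ti(OiPr)4, D-(−)-diisopropyl tartrate, t-BuOOH, 4 Å MS, CH2Cl2, −20 °C) should epoxidise the C5=C6 alkene of F7 to the erythro (5R,6R,7R)-epoxy alcohol F8 much faster than it touches F6. The acetate-bearing allyl unit is not an allylic alcohol and stays inert.
- F6 is then acetylated (Ac2O, pyridine, DMAP) to 17.

Step 3. The most likely failure is proton transfer between Grignard 7 and the acidic C–H bonds of 6 or 8, followed by oligomerisation or prototropic isomerisation of the skipped diyne; SN2' attack to the allenyne is the second risk. The fallback sets out from 6 and returns at 8, and reverses the polarity of the coupling. 6 is lithiated at −78 °C (n-BuLi, Et2O) and silylated (Me3SiCl) to (3-bromoprop-1-yn-1-yl)trimethylsilane F9, an electrophile without an acidic C–H. CuCl-catalysed coupling of F9 with commercial ethynylmagnesium bromide (excess, THF) then gives 8.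

Step 8. The most likely failure is slow turnover, since RhCl(PPh3)3 reduces trans-1,2-disubstituted, aryl-conjugated alkenes sluggishly; forcing conditions would invite alkene migration towards an enol acetate or C–O hydrogenolysis. The fallback goes from 20 directly to 21 by metal-free diimide reduction (2-nitrobenzenesulfonohydrazide, Et3N, CH2Cl2, rt), a concerted syn transfer of two hydrogens that cannot ionise or hydrogenolyse an allylic ester. It makes no new compound.

Step 9. The most likely failure is incomplete methanolysis of the doubly ortho-substituted syringyl pivalate, and oxidative degradation of the electron-rich phenolates during the prolonged basic treatment this would call for. The fallback goes from 21 directly to 22 by reductive ester cleavage with LiAlH4 (THF, 0 °C), which removes all four acyl groups as alcohols within minutes irrespective of hindrance, followed by a mildly acidic Rochelle-salt work-up under argon. It makes no new compound.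

## Further compounds

F1 | step 7 | (1E,3R)-1-[3-methoxy-4-(pivaloyloxy)phenyl]-6-(trimethylsilyl)hex-1-en-5-yn-3-yl acetate | COc1cc(/C=C/[C@H](OC(C)=O)CC#C[Si](C)(C)C)ccc1OC(=O)C(C)(C)C
F2 | step 7 | (1E,3R)-1-[3-methoxy-4-(pivaloyloxy)phenyl]hex-1-en-5-yn-3-yl acetate | COc1cc(/C=C/[C@H](OC(C)=O)CC#C)ccc1OC(=O)C(C)(C)C
F3 | step 7 | (1E,3R,5E)-6-(dicyclohexylboranyl)-1-[3-methoxy-4-(pivaloyloxy)phenyl]hexa-1,5-dien-3-yl acetate | COc1cc(/C=C/[C@H](OC(C)=O)C/C=C/B(C2CCCCC2)C2CCCCC2)ccc1OC(=O)C(C)(C)C
F4 | step 7 | (1E,3R,5E)-1-[3-methoxy-4-(pivaloyloxy)phenyl]-6-(methylzincio)hexa-1,5-dien-3-yl acetate | COc1cc(/C=C/[C@H](OC(C)=O)C/C=C/[Zn]C)ccc1OC(=O)C(C)(C)C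
F5 | step 7 | methylzinc alkoxide of the (1E,3R,5E,7R)-3-acetoxy-hepta-1,5-dien-7-ol (C7–O–ZnCH3 form of 18) | COc1cc(/C=C/[C@H](OC(C)=O)C/C=C/[C@@H](O[Zn]C)c2cc(OC)c(OC(=O)C(C)(C)C)c(OC)c2)ccc1OC(=O)C(C)(C)C
F6 | step 6 | (1R,2E,5E,7R)-7-[3,5-dimethoxy-4-(pivaloyloxy)phenyl]-7-hydroxy-1-[3-methoxy-4-(pivaloyloxy)phenyl]hepta-2,5-dien-1-yl acetate | COc1cc([C@H](OC(C)=O)/C=C/C/C=C/[C@@H](O)c2cc(OC)c(OC(=O)C(C)(C)C)c(OC)c2)ccc1OC(=O)C(C)(C)C
F7 | step 6 | (1R,2E,5E,7S)-7-[3,5-dimethoxy-4-(pivaloyloxy)phenyl]-7-hydroxy-1-[3-methoxy-4-(pivaloyloxy)phenyl]hepta-2,5-dien-1-yl acetate | COc1cc([C@H](OC(C)=O)/C=C/C/C=C/[C@H](O)c2cc(OC)c(OC(=O)C(C)(C)C)c(OC)c2)ccc1OC(=O)C(C)(C)C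
F8 | step 6 | (1R,2E,5R,6R,7R)-7-[3,5-dimethoxy-4-(pivaloyloxy)phenyl]-5,6-epoxy-7-hydroxy-1-[3-methoxy-4-(pivaloyloxy)phenyl]hept-2-en-1-yl acetate | COc1cc([C@@H](O)[C@H]2O[C@@H]2C/C=C/[C@@H](OC(C)=O)c2ccc(OC(=O)C(C)(C)C)c(OC)c2)cc(OC)c1OC(=O)C(C)(C)C
F9 | step 3 | (3-bromoprop-1-yn-1-yl)trimethylsilane | C[Si](C)(C)C#CCBr
F0 | step 8 | none | none
F0 | step 9 | none | none
A1 | alternative 1 | (2S,4R,6S)-2-(4-acetoxy-3-methoxyphenyl)-6-{2-[4-(benzyloxy)-3,5-dimethoxyphenyl]ethyl}tetrahydro-2H-pyran-4-yl trifluoroacetate | O1[C@H](c2ccc(OC(C)=O)c(OC)c2)C[C@H](OC(=O)C(F)(F)F)C[C@@H]1CCc1cc(OC)c(OCc2ccccc2)c(OC)c1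
A2 | alternative 1 | (3S)-1-[4-(benzyloxy)-3,5-dimethoxyphenyl]hex-5-en-3-ol | C=CC[C@@H](O)CCc1cc(OC)c(OCc2ccccc2)c(OC)c1
A3 | alternative 1 | 4-formyl-2-methoxyphenyl acetate | COc1cc(C=O)ccc1OC(C)=O
A4 | alternative 2 | propane-1,3-diol | OCCCO
A5 | alternative 2 | allyl acetate | C=CCOC(C)=O
A6 | alternative 2 | (4S,6S)-nona-1,8-diene-4,6-diol | C=CC[C@H](O)C[C@@H](O)CC=C
A7 | alternative 3 | (2R,4R)-1,2:4,5-diepoxypentane | C1[C@H](O1)C[C@@H]1CO1
A8 | alternative 3 | 2-[4-(benzyloxy)-3-methoxyphenyl]-1,3-dithiane | COc1cc(C2SCCCS2)ccc1OCc1ccccc1
A9 | alternative 3 | 2-[4-(benzyloxy)-3,5-dimethoxyphenyl]-1,3-dithiane | COc1cc(C2SCCCS2)cc(OC)c1OCc1ccccc1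
A10 | alternative 3 | (3R,5R)-1-{2-[4-(benzyloxy)-3-methoxyphenyl]-1,3-dithian-2-yl}-5-{2-[4-(benzyloxy)-3,5-dimethoxyphenyl]-1,3-dithian-2-yl}pentane-2,4-diol (bis-dithiane diol; (3R,5R) in heptane numbering) | COc1cc(C2(C[C@H](O)C[C@@H](O)CC3(c4cc(OC)c(OCc5ccccc5)c(OC)c4)SCCCS3)SCCCS2)ccc1OCc1ccccc1
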